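**Plan** (C1 = CO2H, oxirane = O/C2/C3, alkene = C4=C5, ketone = C6, chain = C7–C22)
1. Retrosynthetic cuts, in order: the C1 acid goes back to CH2O–Si (an oxidation-level helper), then the C5–C6 acyl–vinyl bond is cut, and last the two C–O bonds of the oxirane.
2. Enabling feature: C4=C5–C6=O is an E-enone whose C5 carries only H. It is therefore the syn H/acyl adduct of a terminal alkyne C4≡C5–H, and the key event is a one-flask net hydroacylation of that alkyne.
3. The oxirane ring hangs on the propargylic carbon C3. The metal must therefore end on C5, not C4 (β-oxygen elimination), and must be d0 (no insertion into C3–O). Zr(IV)–H meets both demands.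
4. Forward: the only ring is made first on a C5 enynol and the OH is capped. C5 and C17 are then joined to the full C22 chain with the enone in place, the cap is removed, and C1 is raised to the acid.
5. Stereochemistry: C2 and C3 come from a reagent-controlled Katsuki–Sharpless epoxidation with (−)-tartrate, trans from the E-alkene. The E C4=C5 bond comes from syn hydrozirconation with retention in the metal exchanges.

Key step: step 3

Remark: 1 (E isomer) and 4 are taken as catalogue compounds. In the SMILES of zirconocenes the cyclopentadienyl rings are drawn σ-bound only so that the strings parse.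

Step 1
Reactants: 1 (E)-pent-2-en-4-yn-1-ol
Product: 2 [(2R,3R)-3-ethynyloxiran-2-yl]methanol
Conditions: Ti(OiPr)4 (10 mol %), D-(−)-DIPT (13 mol %), t-BuOOH (2 equiv, decane), 4 Å MS, CH2Cl2, −20 °C; non-aqueous work-up
Reagents that add atoms: tert-butyl hydroperoxide, CC(C)(C)OO
Why: In this Katsuki–Sharpless asymmetric epoxidation the Ti/(−)-tartrate complex binds the allylic OH and should deliver oxygen to the alkene face that gives the (2R,3R) oxirane, the E geometry passing stereospecifically into the trans ring while the alkyne stays untouched.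

Step 2
Reactants: 2 [(2R,3R)-3-ethynyloxiran-2-yl]methanol
Product: 3 tert-butyl{[(2R,3R)-3-ethynyloxiran-2-yl]methoxy}dimethylsilane
Conditions: TBSCl (1.1 equiv), imidazole (2 equiv), CH2Cl2, 0 °C to rt
Reagents that add atoms: tert-butyldimethylsilyl chloride, CC(C)(C)[Si](C)(C)Cl
Why: Imidazole-promoted O-silylation caps the only protic and acylable group before Zr–H and the acid chloride are used, under conditions too mild for Payne rearrangement and without touching a stereocentre.

Step 3
Reactants: 3 tert-butyl{[(2R,3R)-3-ethynyloxiran-2-yl]methoxy}dimethylsilane; 4 heptadecanoyl chloride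
Product: 6 (2R,3R,4E)-1-(tert-butyldimethylsilyloxy)-2,3-epoxydocos-4-en-6-one, via (E)-alkenylzirconocene chloride 5 (not isolated)
Conditions: Cp2Zr(H)Cl (1.1 equiv), THF, 0 °C to rt, dark; then 4 (1.2 equiv), CuBr·SMe2 (10 mol %), 0 °C to rt
Reagents that add atoms: zirconocene chloride hydride (Schwartz reagent), [H][Zr](Cl)(C1C=CC=C1)C2C=CC=C2 (its Cp2ZrCl part stays only in 5; 6 keeps its H)
Why: The Zr–H bond of Cp2Zr(H)Cl adds syn across C4≡C5 through a four-centre transition state, Zr going to the terminal C5 and H to C4, to give (E)-alkenylzirconocene 5; catalytic Cu(I) then takes over the alkenyl group with retention and the alkenylcopper is acylated by 4, which forms the C5–C6 bond and releases Cp2ZrCl2 and Cu(I). The closest known reaction type is the one-pot hydrozirconation/copper(I)-catalysed acylation of alkenylzirconocenes with acid chlorides to (E)-enones, in sum an anti-Markovnikov syn hydroacylation of a terminal alkyne. No ring is closed and no stereocentre is created; the one new stereoelement, the E C4=C5 bond, is fixed by the syn addition and by retention in both transfers, and C2 and C3 are spectators. The step needs regioselectivity (metal on C5) and chemoselectivity (alkyne before oxirane): the branched oxiranyl carbon C3 pushes Zr to C5, reversible Zr–H addition funnels any internal isomer to the terminal one, and alkyne hydrozirconation is much faster than hydride attack on an oxirane when only a slight excess of reagent is used in THF. A d0 Zr(IV) on C5 can neither insert into the propargylic C3–O bond nor lose the ring oxygen by β-elimination, the two paths open to low-valent metals or to a metal on C4. The silyl ether keeps the C1 oxygen from quenching Zr–H or being acylated, and the acid chloride is far more electrophilic than enone 6 or the vinyl oxirane, so it should capture the small stationary amount of alkenylcopper.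

Step 4
Reactants: 6 (2R,3R,4E)-1-(tert-butyldimethylsilyloxy)-2,3-epoxydocos-4-en-6-one
Product: 7 (2R,3R,4E)-2,3-epoxy-1-hydroxydocos-4-en-6-one
Conditions: Et3N·3HF (5 equiv), THF, rt
Reagents that add atoms: none
Why: Fluoride-driven cleavage of the primary silyl ether (desilylation, driven by the strong Si–F bond) runs in a buffered, nearly neutral medium, so it should avoid Payne rearrangement, opening of the electron-poor vinyl oxirane and enolisation of the enone.

Step 5
Reactants: 7 (2R,3R,4E)-2,3-epoxy-1-hydroxydocos-4-en-6-one
Product: 9 (2S,3R,4E)-2,3-epoxy-6-oxodocos-4-enoic acid, via epoxy aldehyde 8 (not isolated)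
Conditions: TEMPO (20 mol %), PhI(OAc)2 (2.5 equiv), MeCN/CH2Cl2/H2O, rt
Reagents that add atoms: water, O
Why: Oxoammonium-mediated oxidation (TEMPO/PhI(OAc)2 in wet solvent) should take the primary carbinol through aldehyde 8 and its hydrate to the acid, leaving enone and oxirane alone and keeping C2 intact in the weakly acidic medium (its descriptor changes from R to S only through the CIP ranking).

**Compound list**
1 | (E)-pent-2-en-4-yn-1-ol | C#C/C=C/CO | starting material
2 | [(2R,3R)-3-ethynyloxiran-2-yl]methanol | C#C[C@H]1O[C@@H]1CO | intermediate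
3 | tert-butyl{[(2R,3R)-3-ethynyloxiran-2-yl]methoxy}dimethylsilane | C#C[C@H]1O[C@@H]1CO[Si](C)(C)C(C)(C)C | intermediate
4 | heptadecanoyl chloride | CCCCCCCCCCCCCCCCC(=O)Cl | starting material
5 | chlorobis(cyclopentadienyl){(E)-2-[(2R,3R)-3-(tert-butyldimethylsilyloxymethyl)oxiran-2-yl]ethenyl}zirconium | Cl[Zr](C1C=CC=C1)(C2C=CC=C2)/C=C/[C@H]3O[C@@H]3CO[Si](C)(C)C(C)(C)C | intermediate
6 | (2R,3R,4E)-1-(tert-butyldimethylsilyloxy)-2,3-epoxydocos-4-en-6-one | CCCCCCCCCCCCCCCCC(=O)/C=C/[C@H]1O[C@@H]1CO[Si](C)(C)C(C)(C)C | intermediate
7 | (2R,3R,4E)-2,3-epoxy-1-hydroxydocos-4-en-6-one | CCCCCCCCCCCCCCCCC(=O)/C=C/[C@H]1O[C@@H]1CO | intermediate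
8 | (2S,3R,4E)-2,3-epoxy-6-oxodocos-4-enal | CCCCCCCCCCCCCCCCC(=O)/C=C/[C@H]1O[C@@H]1C=O | intermediate
9 | (2S,3R,4E)-2,3-epoxy-6-oxodocos-4-enoic acid | CCCCCCCCCCCCCCCCC(=O)/C=C/[C@H]1O[C@@H]1C(=O)O | target

Total step count: 5. Longest linear sequence: 5 steps (1 to 9); 4 enters at step 3.

**Steps most likely to fail**

(a) Step 3.
- Possible failure: hydride transfer from Zr–H to the oxirane, or opening of the ring by the Lewis-acidic zirconium or the acid chloride, may compete with alkyne hydrozirconation. Acyl transfer may also be slow enough for the alkenyl metal to add to the enone already formed.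
- Fallback (from 3, back at 6): the coupling is moved to the alcohol oxidation level, with boron and zinc in place of zirconium and copper and an aldehyde in place of the acid chloride. Compound 3 would be hydroborated with dicyclohexylborane (THF, 0 °C) to the (E)-alkenyldicyclohexylborane F1. The alkenyl group would be passed to zinc with Et2Zn (−78 °C) to give the (E)-alkenyl(ethyl)zinc F2. This would add to purchased heptadecanal to give, after NH4Cl quench, the allylic alcohol F3 as a mixture of C6 epimers. Dess–Martin periodinane (NaHCO3, CH2Cl2) would erase the C6 centre and bring both epimers to 6.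

(b) Step 1.
- Possible failure: epoxidation of the alkynyl-deactivated alkene may be slow, with erosion of facial selectivity, and the small, volatile, water-soluble product may be lost during work-up.
- Fallback (from 1, back at 3): the order of capping and oxidation is reversed, and the directed metal-catalysed epoxidation is replaced by a dioxirane. Compound 1 would first be silylated (TBSCl, imidazole, CH2Cl2) to the lipophilic (E)-enyne silyl ether F4. A Shi epoxidation would follow (D-fructose-derived ketone catalyst, Oxone, K2CO3 buffer, MeCN/dimethoxymethane/H2O, 0 °C). Conjugated E-enynes are a favourable substrate class for it, so it should give 3 directly in the (R,R) series with the alkyne untouched.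

(c) Step 5.
- Possible failure: the oxidation may stall at the aldehyde/hydrate stage in the poorly water-miscible lipid medium, or the oxirane may open during the two late operations on the full epoxy enone.
- Fallback (from 2, back at 9): C1 is oxidised before the coupling and carried through it as a silyl ester.
  - Compound 2 would be oxidised with TEMPO/PhI(OAc)2 in aqueous MeCN through (2S,3R)-3-ethynyloxirane-2-carbaldehyde F5 to (2S,3R)-3-ethynyloxirane-2-carboxylic acid F6.
  - The acid would be silylated (TIPSCl, Et3N, CH2Cl2) to the hydride-tolerant triisopropylsilyl ester F7.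
  - The same hydrozirconation/acylation with 4 would lead through the alkenylzirconocene F8 to the triisopropylsilyl ester of the target F9.
  - Et3N·3HF (THF, 0 °C) would free 9 in one mild last operation.

**Further compounds**
F1 | step 3 | dicyclohexyl{(E)-2-[(2R,3R)-3-(tert-butyldimethylsilyloxymethyl)oxiran-2-yl]ethenyl}borane | C1CCC(CC1)B(C2CCCCC2)/C=C/[C@H]3O[C@@H]3CO[Si](C)(C)C(C)(C)C
F2 | step 3 | ethyl{(E)-2-[(2R,3R)-3-(tert-butyldimethylsilyloxymethyl)oxiran-2-yl]ethenyl}zinc | CC[Zn]/C=C/[C@H]1O[C@@H]1CO[Si](C)(C)C(C)(C)C
F3 | step 3 | (2R,3R,4E,6RS)-1-(tert-butyldimethylsilyloxy)-2,3-epoxydocos-4-en-6-ol | CCCCCCCCCCCCCCCCC(O)/C=C/[C@H]1O[C@@H]1CO[Si](C)(C)C(C)(C)C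
F4 | step 1 | (E)-tert-butyldimethyl(pent-2-en-4-yn-1-yloxy)silane | C#C/C=C/CO[Si](C)(C)C(C)(C)C
F5 | step 5 | (2S,3R)-3-ethynyloxirane-2-carbaldehyde | C#C[C@H]1O[C@@H]1C=O
F6 | step 5 | (2S,3R)-3-ethynyloxirane-2-carboxylic acid | C#C[C@H]1O[C@@H]1C(=O)O
F7 | step 5 | triisopropylsilyl (2S,3R)-3-ethynyloxirane-2-carboxylate | C#C[C@H]1O[C@@H]1C(=O)O[Si](C(C)C)(C(C)C)C(C)C
F8 | step 5 | chlorobis(cyclopentadienyl){(E)-2-[(2R,3S)-3-(triisopropylsilyloxycarbonyl)oxiran-2-yl]ethenyl}zirconium | Cl[Zr](C1C=CC=C1)(C2C=CC=C2)/C=C/[C@H]3O[C@@H]3C(=O)O[Si](C(C)C)(C(C)C)C(C)C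
F9 | step 5 | triisopropylsilyl (2S,3R,4E)-2,3-epoxy-6-oxodocos-4-enoate | CCCCCCCCCCCCCCCCC(=O)/C=C/[C@H]1O[C@@H]1C(=O)O[Si](C(C)C)(C(C)C)C(C)C
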